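**Retrosynthetic overview**
1. Final C–C bond: sp3–sp2 Negishi coupling between the benzylic CH2 (C7') and ring B, joining primary iodide 13 (ring A plus the 8S,8'R dimethyl diad) to aryl bromide 7 (rings B and C with the 7''S,8''R ether-alcohol), then global debenzylation.
2. Iodide 13: from meso anhydride 9 by Rh-catalysed enantioselective aryl-zinc desymmetrisation (sets C8 and C8' together), then C=O → CH2 and CO2H → CH2I.
3. Bromide 7: C8''–O bond by Mitsunobu inversion of (S)-lactate with 4-bromo-2,6-dimethoxyphenol; C7''–aryl bond by Weinreb ketone synthesis; 7''S by chelation-controlled reduction.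
4. No ring is formed: all three benzene rings are purchased (1, and 5 used twice).

Assumption: 1 and 5 are commercial (5 is otherwise one step from 4-bromoguaiacol and BnBr), and the Taddol-PNMe2 enantiomer in step 6 is whichever gives (2S,3R)-10.

**Fragment B–C**

Step 1
Reactants: 1, 4-bromo-2,6-dimethoxyphenol; 2, ethyl (S)-lactate
Product: 3, ethyl (2R)-2-(4-bromo-2,6-dimethoxyphenoxy)propanoate
Conditions: PPh3, DIAD, THF, 0 °C → rt
Reagents that add atoms: none beyond 1 and 2
Why: Mitsunobu etherification of the acidic phenol with the ester-activated secondary alcohol goes by SN2 inversion, turning (S)-lactate into the (R)-aryloxy centre that becomes C8''.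

Step 2
Reactants: 3
Product: 4, (2R)-2-(4-bromo-2,6-dimethoxyphenoxy)-N-methoxy-N-methylpropanamide
Conditions: MeNH(OMe)·HCl, i-PrMgCl, THF, −20 → 0 °C
Reagents that add atoms: N,O-dimethylhydroxylamine hydrochloride, CNOC.Cl
Why: Weinreb amidation through the magnesium amide does not touch the stereocentre, and the electron-rich aryl bromide does not exchange with i-PrMgCl at this temperature.

Step 3
Reactants: 4; 5, 1-(benzyloxy)-4-bromo-2-methoxybenzene (as its Grignard reagent)
Product: 6, (2R)-1-[4-(benzyloxy)-3-methoxyphenyl]-2-(4-bromo-2,6-dimethoxyphenoxy)propan-1-one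
Conditions: 5, Mg, THF; then 4, THF, 0 °C; cold aq NH4Cl
Reagents that add atoms: none beyond 4 and 5
Why: Weinreb ketone synthesis; the chelated tetrahedral intermediate prevents over-addition and keeps the α-centre non-enolisable until the mildly acidic quench.

Step 4
Reactants: 6
Product: 7, (1S,2R)-1-[4-(benzyloxy)-3-methoxyphenyl]-2-(4-bromo-2,6-dimethoxyphenoxy)propan-1-ol (erythro)
Conditions: Zn(BH4)2, Et2O, −20 → 0 °C
Reagents that add atoms: none
Why: Cram-chelate reduction; Zn bridges the C=O and aryloxy oxygens and hydride attacks the face anti to the methyl, giving the erythro alcohol (7''S from 8''R), with the minor threo isomer removed by chromatography.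

**Fragment A**

Step 5
Reactants: 8, meso-2,3-dimethylsuccinic acid
Product: 9, cis-2,3-dimethylsuccinic anhydride, (3R,4S)-3,4-dimethyloxolane-2,5-dione
Conditions: AcCl, reflux, 2 h; evaporate
Reagents that add atoms: none
Why: Cyclodehydration under non-basic conditions keeps the cis (meso) relationship of the two methyls.

Step 6
Reactants: 9; 5 (as its arylzinc)
Product: 10, (2S,3R)-4-[4-(benzyloxy)-3-methoxyphenyl]-2,3-dimethyl-4-oxobutanoic acid
Conditions: 5, n-BuLi, THF, −78 °C; Zn(OTf)2; then 9, [Rh(cod)Cl]2 (4 mol %), Taddol-PNMe2 (8 mol %, enantiomer as required for 10), THF/DMF, 50 °C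
Reagents that add atoms: none beyond 9 and 5
Why: Rh-catalysed enantioselective desymmetrising acyl cross-coupling of a meso anhydride with an arylzinc; the anti diad comes from the anhydride and the ligand picks one enantiotopic C–O bond, setting C8 and C8' together (upgrade ee by crystallising 10 as its 1-phenylethylammonium salt, since a minor enantiomer would later give a remote, hard-to-separate diastereomer).

Step 7
Reactants: 10
Product: 11, (2S,3S)-4-[4-(benzyloxy)-3-methoxyphenyl]-2,3-dimethylbutanoic acid
Conditions: Et3SiH (4 equiv), TFA/CH2Cl2, 0 °C → rt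
Reagents that add atoms: none
Why: Ionic hydrogenation (Kursanov–Parnes) takes the electron-rich aryl ketone, or its transient γ-lactone, to the methylene faster than the α-centre enolises, and the aryl benzyl ether and acid are tolerated.

Step 8
Reactants: 11
Product: 12, (2S,3S)-4-[4-(benzyloxy)-3-methoxyphenyl]-2,3-dimethylbutan-1-ol
Conditions: BH3·SMe2, THF, 0 °C → rt
Reagents that add atoms: none
Why: Chemoselective borane reduction of the carboxylic acid, with no epimerisable intermediate.

Step 9
Reactants: 12
Product: 13, 1-(benzyloxy)-4-[(2S,3S)-4-iodo-2,3-dimethylbutyl]-2-methoxybenzene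
Conditions: I2, PPh3, imidazole, CH2Cl2, 0 °C → rt
Reagents that add atoms: iodine, II
Why: Appel-type (Garegg–Samuelsson) iodination of the primary alcohol; the stereocentres are not involved.

**Union and deprotection**

Step 10
Reactants: 13 (1.5 equiv, as its alkylzinc iodide); 7
Product: 14, (1S,2R)-1-[4-(benzyloxy)-3-methoxyphenyl]-2-{4-[(2R,3S)-4-(4-(benzyloxy)-3-methoxyphenyl)-2,3-dimethylbutyl]-2,6-dimethoxyphenoxy}propan-1-ol
Conditions: 13, Zn dust, LiCl, THF, 50 °C; then 7, Pd(OAc)2 (4 mol %), SPhos (8 mol %), THF, rt → 50 °C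
Reagents that add atoms: none beyond 13 and 7
Why: Negishi sp3–sp2 coupling; Zn inserts into the primary iodide and Pd/SPhos couples it with the unhindered electron-rich aryl bromide, conditions that tolerate a free secondary OH, and all four stereocentres are remote from the reacting carbons.

Step 11
Reactants: 14
Product: 15, (+)-(7''S,8S,8'R,8''R)-4,4''-dihydroxy-3,3',3'',5'-tetramethoxy-4',8''-oxy-8,8'-sesquineolignan-7''-ol (target)
Conditions: H2 (1 atm), 10% Pd/C, EtOAc, rt
Reagents that add atoms: none
Why: Neutral hydrogenolysis removes both aryl benzyl ethers, while the secondary benzylic alcohol and the alkyl aryl ethers survive short, acid-free exposure.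

**Compound list**
1 | 4-bromo-2,6-dimethoxyphenol | COc1cc(Br)cc(OC)c1O | starting material
2 | ethyl (S)-lactate | C[C@H](O)C(=O)OCC | starting material
3 | ethyl (2R)-2-(4-bromo-2,6-dimethoxyphenoxy)propanoate | COc1cc(Br)cc(OC)c1O[C@H](C)C(=O)OCC | intermediate
4 | (2R)-2-(4-bromo-2,6-dimethoxyphenoxy)-N-methoxy-N-methylpropanamide | COc1cc(Br)cc(OC)c1O[C@H](C)C(=O)N(C)OC | intermediate
5 | 1-(benzyloxy)-4-bromo-2-methoxybenzene | COc1cc(Br)ccc1OCc1ccccc1 | starting material
6 | (2R)-1-[4-(benzyloxy)-3-methoxyphenyl]-2-(4-bromo-2,6-dimethoxyphenoxy)propan-1-one | COc1cc(Br)cc(OC)c1O[C@H](C)C(=O)c1ccc(OCc2ccccc2)c(OC)c1 | intermediate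
7 | (1S,2R)-1-[4-(benzyloxy)-3-methoxyphenyl]-2-(4-bromo-2,6-dimethoxyphenoxy)propan-1-ol | COc1cc(Br)cc(OC)c1O[C@H](C)[C@@H](O)c1ccc(OCc2ccccc2)c(OC)c1 | intermediate
8 | meso-2,3-dimethylsuccinic acid | C[C@H](C(=O)O)[C@@H](C)C(=O)O | starting material
9 | cis-2,3-dimethylsuccinic anhydride | C[C@H]1C(=O)OC(=O)[C@H]1C | intermediate
10 | (2S,3R)-4-[4-(benzyloxy)-3-methoxyphenyl]-2,3-dimethyl-4-oxobutanoic acid | COc1cc(C(=O)[C@H](C)[C@H](C)C(=O)O)ccc1OCc1ccccc1 | intermediate
11 | (2S,3S)-4-[4-(benzyloxy)-3-methoxyphenyl]-2,3-dimethylbutanoic acid | COc1cc(C[C@H](C)[C@H](C)C(=O)O)ccc1OCc1ccccc1 | intermediate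
12 | (2S,3S)-4-[4-(benzyloxy)-3-methoxyphenyl]-2,3-dimethylbutan-1-ol | COc1cc(C[C@H](C)[C@H](C)CO)ccc1OCc1ccccc1 | intermediate
13 | 1-(benzyloxy)-4-[(2S,3S)-4-iodo-2,3-dimethylbutyl]-2-methoxybenzene | COc1cc(C[C@H](C)[C@H](C)CI)ccc1OCc1ccccc1 | intermediate
14 | 4,4''-di-O-benzyl ether of the target | COc1cc(C[C@H](C)[C@H](C)Cc2cc(OC)c(O[C@H](C)[C@@H](O)c3ccc(OCc4ccccc4)c(OC)c3)c(OC)c2)ccc1OCc1ccccc1 | intermediate
15 | (+)-(7''S,8S,8'R,8''R)-4,4''-dihydroxy-3,3',3'',5'-tetramethoxy-4',8''-oxy-8,8'-sesquineolignan-7''-ol | COc1cc(C[C@H](C)[C@H](C)Cc2cc(OC)c(O[C@H](C)[C@@H](O)c3ccc(O)c(OC)c3)c(OC)c2)ccc1O | target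

**Totals**
Total steps: 11. Longest linear sequence: 7 (steps 5–11, from 8); the B–C branch is 6 (steps 1–4, 10, 11).

**Steps most likely to fail, with fallbacks**
1. Step 6 (ee typically below 95%, arylzinc quality). Fallback: cinchona-alkaloid-catalysed methanolysis of 9 to the hemiester, BH3 reduction and lactonisation to cis-3,4-dimethylbutyrolactone, TMSI/EtOH opening to the iodo ester, Negishi coupling with 5, then ester reduction and iodination to 13. This route has no enolisable ketone, and either enantiomeric series is reachable by reducing the acid or the ester terminus.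
2. Step 7 (partial loss of the benzyl ether in TFA, or epimerisation α to the ketone). Fallback: H2, Pd/C, AcOH to reduce C=O to CH2 and remove the benzyl group together, then BnBr/K2CO3 (benzyl ether and benzyl ester) and LiAlH4 to reach 12.
3. Step 10 (alkylzinc protonation by the free OH, slow oxidative addition). Fallback: couple the zinc reagent from 13 with TBS-protected 1, remove the silyl group, and build the side chain on the core phenol in a linear endgame (Mitsunobu with 2, Weinreb amide, Grignard of 5, Zn(BH4)2, hydrogenolysis).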